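## Structural features

The target is a 3,3a-dihydrobenzofuran-6(2H)-one: an oxolane ring (O1, C2, C3, C3a, C7a) fused through the C3a–C7a bond to a cross-conjugated cyclohexa-2,5-dienone (C3a, C4, C5, C6, C7, C7a). The six-membered ring carries an enol-ether methoxyl at C5 and the ketone at C6, and O1–C7a=C7–C6=O is a vinylogous ester. C2 bears the 3,4,5-trimethoxyphenyl group, C3 a methyl group and C3a an allyl group. The three stereocentres are contiguous: C2 (R) and C3 (S) hold aryl and methyl on the same face of the oxolane, and the quaternary C3a (S) holds allyl on the opposite face. The fragile points are: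

- the C2–O1 bond, which is benzylic to an electron-rich arene and ends in a vinylogous carboxylate oxygen, so acid can ionise it and turn the cis pair into the more stable trans pair;
- the dienone, which can rearomatise by [3,3] allyl shifts towards C5 or C7, by acid, or by one-electron reduction with loss of allyl;
- the terminal alkene.

The real difficulty is the quaternary C3a next to C3, combined with the less stable cis arrangement at C2/C3. The key step uses the fact that the six-membered ring is a dearomatised 1,2,4-trioxygenated benzene. C4 to C7, with the C5 methoxyl and the C6 oxygen, are the four carbons of 3-methoxybut-3-en-2-one; C3a and C7a are the α-carbon and carbonyl carbon of a γ-butyrolactone that already holds C2, C3 and O1. Once the ring is aromatic, C3a is para to the C6 oxygen, so the allyl group can be brought in last on the face left open by the cis methyl and aryl groups.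

## Logic of the disconnections

**22 from 21.** The C7–H bond is traced back to C7–Br. The halogen is needed one step earlier to close the ortho position beside the C6 oxygen. Removing it last leaves every skeletal bond and all three stereocentres in place. The forward step must reduce a vinylic C–Br bond α to the ketone without putting electrons into the dienone (which would expel allyl) and without acid (which would ionise C2–O1).

**21 from 18 and 19 (through 20).** The bond from C3a to the allyl CH2 is cut. This returns the dienone to an aromatic ring and removes the quaternary stereocentre; the allyl group is traced through the O-allyl compound 20 to 19. The cut is made here because C3a is para to the C6 oxygen and, in the flat bicyclic phenoxide, the face anti to the C3 methyl is the open one. The forward step must favour C-allylation at C3a over the reversible O-allylation and must rest on the dienone side. C5 (methoxyl) and C7 (bromine) are occupied, so no ortho C-allyl phenol can form by tautomerisation.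

**18 from 17.** The C7–Br bond is cut. The gain is small, but the forward demand is clear: one bromination ortho to the free hydroxyl in the presence of a second electron-rich arene.

**17 from 13.** The C4=C5 unsaturation, and with it the aromatic sextet, is removed. 13 is one oxidation level lower and already has the C5 methoxyl, the C6 oxygen and O1 on their final carbons. The forward step must dehydrogenate through the α'-carbon C5 and not through C3a towards C3.

**13 from 8 and 10.** The C3a–C4 and C7–C7a bonds are cut; O1–C7a is opened and re-closed in the same operation. The carbocycle falls apart into a four-carbon enone that carries the methoxyl and a lactone that carries C2, C3 and O1 with their stereochemistry. The forward step needs conjugate addition followed by acylation and makes no lasting stereocentre.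

**10 from 9.** The C=C bond of 10 is traced to loss of methanol from a ketal. The forward step needs only acid and removal of methanol, but the product polymerises and must be used fresh.

**8 from 6, and 6 from 4.** The lactone carbonyl is traced to a primary alcohol and then to a terminal alkene. The two stereocentres of 8 then sit in a homoallylic alcohol. The forward steps need anti-Markovnikov hydration and oxidation of the primary alcohol in preference to the benzylic one.

**4 from 1 and 2.** The bond between the carbinol carbon and the methyl-bearing carbon (later C2–C3) is cut. A crotyl transfer through a closed chair transition state turns Z-alkene geometry into the syn relationship that becomes cis in 8, and a chiral acid selects the aldehyde face. This replaces a one-step carbene-catalysed coupling of an enal with 1. That coupling would give 8 directly, but it is not expected to control absolute configuration, or fully the cis/trans ratio, with a β-methyl enal and an electron-rich aldehyde. The forward step must be syn- and Re-face-selective.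

## Other disconnections considered

**Alternative 1:** The cut is C2–C3 of the oxolane. The forward key step decomposes the aryl(methyl)diazomethane A2 with Rh2(PTAD)4 (tetrakis[(1-adamantyl)(N-phthalimido)acetato]dirhodium) of the handedness required for the 2R,3S product. The carbene inserts into the benzylic ether C–H bond and closes the oxolane to A1, which is the same compound as 20.
- In favour: C2 and C3 are set in one catalyst-controlled step, and insertions of this kind are expected to favour the cis relationship. On stereocontrol this is the equal of the chosen plan. It is better in one respect: no acid-mediated ring closure and no selenium oxidation touch the cis pair.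
- Against: A2 requires a penta-substituted acetophenone built by several regioselective arene operations. Its methyl-substituted carbene has β-hydrogens, so 1,2-hydride shift to a vinylarene competes with insertion.
- Comparison: from A1 the plan needs the same allyl transfer and debromination as the chosen route, so the last two risks are shared. Step economy is about equal once the arene synthesis is counted. The chosen plan obtains the substitution pattern from the polarity of an annulation rather than from arene chemistry.

**Alternative 2:** The cut is C3a–C7a. The forward key step heats the 4-alkenylcyclobutenone A4, which should open to a dienylketene and close by 6π-electrocyclisation to the cyclohexa-2,4-dienone A3. Desilylation and closure of the oxolane onto the C7a carbonyl, with loss of the isopropyl group, would then give 22.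
- In favour: the quaternary C3a and its allyl group are made without any aromatic intermediate, blocking halogen or redox adjustment of the ring. On that point it is better than the chosen plan. The ring expansion is a well-established reaction type.
- Against: the C3a configuration arises in the electrocyclisation and is controlled only by the adjacent acyclic stereocentre and the alkene geometry. That is a weaker bias than the anti-to-methyl approach on the bicyclic phenoxide of the chosen plan. The stereodefined trisubstituted alkenyl fragment with two stereocentres needs its own multistep synthesis. The final acid-mediated closure threatens the cis pair at least as much as step 5 does.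
- Comparison: convergence is equal; the stereochemical risk is moved from a late, substrate-controlled step to an early one that is hard to predict; the total step count is likely higher.

**Alternative 3:** The cut is C5–C6. The forward key step deprotonates the α-methoxy sulfone A6; the C5 carbanion attacks the ester carbon of the exocyclic vinylogous carbonate and closes the six-membered ring to A5. Loss of the sulfinate into C4–C5 would give 22 directly.
- In favour: C3a is set by two successive lactone enolate alkylations, allyl second and therefore anti to methyl. This is kinetic, well-precedented control and is the equal or the better of the dearomative allylation. No aromatic intermediate and no late reduction are needed.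
- Against: a vinylogous carbonate is a poor acyl acceptor and the tertiary carbanion is hindered. A5 has no acidic hydrogen between carbonyl and sulfone, so the closure is not driven by enolate formation and may revert. The exocyclic alkene must be E, and converting a hindered α,α-disubstituted lactone carbonyl into it is difficult.
- Comparison: the stereochemical logic is sound, but the linear sequence is clearly longer and the ring closure is thermodynamically less secure than the Michael–Claisen step, which ends in a stabilised diketonate.

Key step: step 5

Remark on the structures: the descriptors and SMILES strings of 8, 13, A1, A3 and A5 were re-derived from 22 and agree with it (aryl and methyl cis, allyl anti to methyl, 22 = 2R,3S,3aS); no structure needed correction. Two design changes are made: 8 is reached by catalyst-controlled crotylboration, and the allyl group is delivered in one palladium-catalysed operation from an allyl carbonate.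

Assumption: the (R)-configured phosphoric acid directs the crotyl group to the Re face of 1; if the opposite sense is found, its enantiomer is used with no other change.

## Steps

Step 1
Reactants: 1 3,4,5-trimethoxybenzaldehyde; 2 4,4,5,5-tetramethyl-2-[(2Z)-but-2-en-1-yl]-1,3,2-dioxaborolane
Product: 4 (1R,2S)-2-methyl-1-(3,4,5-trimethoxyphenyl)but-3-en-1-ol, via O-pinacolboryl ether 3 (not isolated)
Conditions: (R)-3,3'-bis(2,4,6-triisopropylphenyl)-1,1'-binaphthalene-2,2'-diyl hydrogen phosphate (5 mol%), 4 Å sieves, PhMe, −30 °C; aq. NaHCO3
Reagents that add atoms: none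
Why: Chiral phosphoric acid catalysed crotylboration through a closed chair (Zimmerman–Traxler) transition state: the Z boronate gives the syn alcohol and the catalyst selects the Re face of the aldehyde, which sets both stereocentres that become C2 and C3.

Step 2
Reactants: 4 (1R,2S)-2-methyl-1-(3,4,5-trimethoxyphenyl)but-3-en-1-ol
Product: 6 (1R,2S)-2-methyl-1-(3,4,5-trimethoxyphenyl)butane-1,4-diol, via bis(boryl) adduct 5 (not isolated)
Conditions: 9-borabicyclo[3.3.1]nonane (2.5 equiv), THF, 0 → 25 °C; NaOH, H2O2, 0 → 25 °C
Reagents that add atoms: hydrogen peroxide, OO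
Why: Anti-Markovnikov hydroboration–oxidation of the monosubstituted alkene; one equivalent of borane is consumed by the free hydroxyl and no stereocentre is touched.

Step 3
Reactants: 6 (1R,2S)-2-methyl-1-(3,4,5-trimethoxyphenyl)butane-1,4-diol
Product: 8 (4S,5R)-4-methyl-5-(3,4,5-trimethoxyphenyl)dihydrofuran-2(3H)-one, via lactol 7 (not isolated)
Conditions: 2,2,6,6-tetramethylpiperidine-1-oxyl (10 mol%), PhI(OAc)2 (2.5 equiv), CH2Cl2, 25 °C
Reagents that add atoms: none
Why: Nitroxyl-catalysed oxidative lactonisation of a 1,4-diol: the primary alcohol is oxidised first, the aldehyde closes to lactol 7, and 7 is oxidised on to the lactone, so the benzylic hydroxyl is engaged before it can be oxidised.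

Step 4
Reactants: 9 3,3-dimethoxybutan-2-one
Product: 10 3-methoxybut-3-en-2-one
Conditions: p-toluenesulfonic acid monohydrate (cat.), hydroquinone (trace), neat, 140–160 °C, MeOH distilled off; product distilled at reduced pressure
Reagents that add atoms: none
Why: Acid-catalysed loss of methanol from the ketal (enol ether formation), driven by removal of methanol; the enone is kept cold with inhibitor and used fresh.

Step 5
Reactants: 8 (4S,5R)-4-methyl-5-(3,4,5-trimethoxyphenyl)dihydrofuran-2(3H)-one; 10 3-methoxybut-3-en-2-one
Product: 13 (2R,3S,3aS)-5-methoxy-3-methyl-2-(3,4,5-trimethoxyphenyl)-3,3a,4,5-tetrahydrobenzofuran-6(2H)-one, via Michael adduct 11 (not isolated), via hydroxy dione 12 (not isolated)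
Conditions: LiN(iPr)2 (1.05 equiv), THF, −78 °C; 10 (1.2 equiv), −78 → 25 °C; AcOH (1.1 equiv); pyridinium p-toluenesulfonate (cat.), 4 Å sieves, CH2Cl2, 25 °C
Reagents that add atoms: none
Why: The lithium enolate of 8 adds through its α-carbon to the unsubstituted β-carbon of 10 (Michael addition, C3a–C4), the resulting α-methoxy enolate equilibrates by proton transfer to the methyl-ketone enolate, and this carbon attacks the lactone carbonyl (Claisen acylation, C7–C7a). The closest known reaction type is the Michael–Claisen annulation of ester enolates with enones to cyclohexane-1,3-diones, here with a lactone as the ester. The carbocycle closes 6-exo-trig; the tetrahedral intermediate expels the benzylic alkoxide, which is quenched by the new 1,3-dione, so the lithium diketonate of 12 is the thermodynamic sink that drives the enolate equilibration and the reversal of any 1,2-adduct. On mild acidification the C2 hydroxyl re-closes the oxolane 5-exo-trig on the C7a carbonyl and the hemiketal dehydrates into conjugation to give the vinylogous ester 13. C3a is set by approach of the enone to the enolate face opposite the cis methyl and aryl groups, and C5 is not controlled (13 is carried on as a C5 epimer mixture); both centres are erased in step 6. The step needs 1,4- over 1,2-addition (secured by the unhindered alkene terminus of 10 and by the thermodynamic funnel), C- over O-acylation (only C-acylation leads to the diketonate) and retention at C2 and C3, which holds because only the acyl C–O bond is broken and the pyridinium salt is too weak an acid to ionise the benzylic C2–O bond.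

Step 6
Reactants: 13 (2R,3S,3aS)-5-methoxy-3-methyl-2-(3,4,5-trimethoxyphenyl)-3,3a,4,5-tetrahydrobenzofuran-6(2H)-one
Product: 17 (2R,3S)-5-methoxy-3-methyl-2-(3,4,5-trimethoxyphenyl)-2,3-dihydrobenzofuran-6-ol, via selenide 14 (not isolated), via selenoxide 15 (not isolated), via dienone tautomer 16 (not isolated)
Conditions: LiN(iPr)2 (1.1 equiv), THF, −78 °C; PhSeCl; then 3-chloroperbenzoic acid (1.0 equiv), CH2Cl2, −78 °C; iPr2NH, −78 → 25 °C
Reagents that add atoms: none
Why: Kinetic deprotonation of the vinylogous ester at the α'-carbon C5, selenenylation and selenoxide syn-elimination into C4–C5; the dienone 16 has an acidic C3a–H and tautomerises to the phenol, which erases C3a and C5. Oxidation at −78 °C with one equivalent of peracid and an amine scavenger keeps selenium-derived oxidants away from the electron-rich phenol.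

Step 7
Reactants: 17 (2R,3S)-5-methoxy-3-methyl-2-(3,4,5-trimethoxyphenyl)-2,3-dihydrobenzofuran-6-ol
Product: 18 (2R,3S)-7-bromo-5-methoxy-3-methyl-2-(3,4,5-trimethoxyphenyl)-2,3-dihydrobenzofuran-6-ol
Conditions: N-bromosuccinimide (1.0 equiv), iPr2NH (10 mol%), CH2Cl2, −40 → 0 °C
Reagents that add atoms: N-bromosuccinimide, O=C1CCC(=O)N1Br
Why: Electrophilic aromatic bromination ortho to the free phenol: C7 is the only open position ortho or para to the hydroxyl, since C5 and C3a are substituted. Amine-mediated bromination at low temperature favours it over the trimethoxyphenyl ring.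

Step 8
Reactants: 18 (2R,3S)-7-bromo-5-methoxy-3-methyl-2-(3,4,5-trimethoxyphenyl)-2,3-dihydrobenzofuran-6-ol; 19 allyl tert-butyl carbonate
Product: 21 (2R,3S,3aS)-3a-allyl-7-bromo-5-methoxy-3-methyl-2-(3,4,5-trimethoxyphenyl)-3,3a-dihydrobenzofuran-6(2H)-one, via allyl ether 20 (not isolated)
Conditions: Pd(PPh3)4 (5 mol%), THF, 25 → 45 °C, degassed
Reagents that add atoms: none
Why: Tsuji–Trost alkylative dearomatisation: zerovalent palladium ionises 19 with loss of CO2, the phenoxide of 18 is first O-allylated to 20, and 20 is re-ionised until the carbon para to oxygen (C3a) attacks the π-allyl ligand, C5 and C7 being occupied by methoxyl and bromine. Attack comes from the ring face opposite the cis C3-methyl and C2-aryl groups, which sets C3a with allyl anti to methyl. The dienone should be the resting state because of its vinylogous ester and the relief of the crowded 5,6,7-trisubstituted ether.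

Step 9
Reactants: 21 (2R,3S,3aS)-3a-allyl-7-bromo-5-methoxy-3-methyl-2-(3,4,5-trimethoxyphenyl)-3,3a-dihydrobenzofuran-6(2H)-one
Product: 22 (2R,3S,3aS)-3a-allyl-5-methoxy-3-methyl-2-(3,4,5-trimethoxyphenyl)-3,3a-dihydrobenzofuran-6(2H)-one
Conditions: Zn dust, NH4Cl, THF/EtOH/H2O, 0 → 25 °C
Reagents that add atoms: none
Why: Zinc-mediated reductive dehalogenation of an α-bromo enone: the C7–Br bond of the 2-bromo-3-alkoxy-enone is the most easily reduced site. The buffered, near-neutral medium avoids ionising the C2–O1 bond, and no stereocentre is touched.

## Compound list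

1 | 3,4,5-trimethoxybenzaldehyde | COc1cc(C=O)cc(OC)c1OC | starting material
2 | 4,4,5,5-tetramethyl-2-[(2Z)-but-2-en-1-yl]-1,3,2-dioxaborolane | C/C=C\CB1OC(C)(C)C(C)(C)O1 | starting material
3 | 4,4,5,5-tetramethyl-2-{[(1R,2S)-2-methyl-1-(3,4,5-trimethoxyphenyl)but-3-en-1-yl]oxy}-1,3,2-dioxaborolane (formed in the flask) | CC1(C)OB(O[C@@H](c2cc(OC)c(OC)c(OC)c2)[C@@H](C)C=C)OC1(C)C | intermediate
4 | (1R,2S)-2-methyl-1-(3,4,5-trimethoxyphenyl)but-3-en-1-ol | O[C@@H](c1cc(OC)c(OC)c(OC)c1)[C@@H](C)C=C | intermediate
5 | 9-{[(1R,2S)-4-(9-borabicyclo[3.3.1]nonan-9-yl)-2-methyl-1-(3,4,5-trimethoxyphenyl)butyl]oxy}-9-borabicyclo[3.3.1]nonane (formed in the flask) | O(B1C2CCCC1CCC2)[C@@H](c1cc(OC)c(OC)c(OC)c1)[C@@H](C)CCB1C2CCCC1CCC2 | intermediate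
6 | (1R,2S)-2-methyl-1-(3,4,5-trimethoxyphenyl)butane-1,4-diol | O[C@@H](c1cc(OC)c(OC)c(OC)c1)[C@@H](C)CCO | intermediate
7 | (4S,5R)-4-methyl-5-(3,4,5-trimethoxyphenyl)oxolan-2-ol, both anomers (formed in the flask) | OC1O[C@@H](c2cc(OC)c(OC)c(OC)c2)[C@@H](C)C1 | intermediate
8 | (4S,5R)-4-methyl-5-(3,4,5-trimethoxyphenyl)dihydrofuran-2(3H)-one | O=C1O[C@@H](c2cc(OC)c(OC)c(OC)c2)[C@@H](C)C1 | intermediate
9 | 3,3-dimethoxybutan-2-one | CC(=O)C(C)(OC)OC | starting material
10 | 3-methoxybut-3-en-2-one | CC(=O)C(=C)OC | intermediate
11 | (3S,4S,5R)-3-(2-methoxy-3-oxobutyl)-4-methyl-5-(3,4,5-trimethoxyphenyl)dihydrofuran-2(3H)-one, epimers at the methoxy carbon (formed in the flask) | CC(=O)C(OC)C[C@@H]1C(=O)O[C@@H](c2cc(OC)c(OC)c(OC)c2)[C@H]1C | intermediate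
12 | (4S)-4-[(1R,2S)-1-hydroxy-1-(3,4,5-trimethoxyphenyl)propan-2-yl]-6-methoxycyclohexane-1,3-dione, C6 epimers (formed in the flask) | COC1C[C@H](C(=O)CC1=O)[C@H](C)[C@@H](O)c1cc(OC)c(OC)c(OC)c1 | intermediate
13 | (2R,3S,3aS)-5-methoxy-3-methyl-2-(3,4,5-trimethoxyphenyl)-3,3a,4,5-tetrahydrobenzofuran-6(2H)-one, C5 epimers (5S drawn) | CO[C@H]1C[C@@H]2C(=CC1=O)O[C@@H](c1cc(OC)c(OC)c(OC)c1)[C@H]2C | intermediate
14 | (2R,3S,3aS)-5-methoxy-3-methyl-5-(phenylselanyl)-2-(3,4,5-trimethoxyphenyl)-3,3a,4,5-tetrahydrobenzofuran-6(2H)-one, C5 epimers (formed in the flask) | COC1([Se]c3ccccc3)C[C@@H]2C(=CC1=O)O[C@@H](c1cc(OC)c(OC)c(OC)c1)[C@H]2C | intermediate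
15 | (2R,3S,3aS)-5-methoxy-3-methyl-5-(phenylseleninyl)-2-(3,4,5-trimethoxyphenyl)-3,3a,4,5-tetrahydrobenzofuran-6(2H)-one (formed in the flask) | COC1([Se](=O)c3ccccc3)C[C@@H]2C(=CC1=O)O[C@@H](c1cc(OC)c(OC)c(OC)c1)[C@H]2C | intermediate
16 | (2R,3S,3aR)-5-methoxy-3-methyl-2-(3,4,5-trimethoxyphenyl)-3,3a-dihydrobenzofuran-6(2H)-one (formed in the flask) | COC1=C[C@@H]2C(=CC1=O)O[C@@H](c1cc(OC)c(OC)c(OC)c1)[C@H]2C | intermediate
17 | (2R,3S)-5-methoxy-3-methyl-2-(3,4,5-trimethoxyphenyl)-2,3-dihydrobenzofuran-6-ol | COc1cc2c(cc1O)O[C@@H](c1cc(OC)c(OC)c(OC)c1)[C@H]2C | intermediate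
18 | (2R,3S)-7-bromo-5-methoxy-3-methyl-2-(3,4,5-trimethoxyphenyl)-2,3-dihydrobenzofuran-6-ol | COc1cc2c(c(Br)c1O)O[C@@H](c1cc(OC)c(OC)c(OC)c1)[C@H]2C | intermediate
19 | allyl tert-butyl carbonate | C=CCOC(=O)OC(C)(C)C | starting material
20 | (2R,3S)-6-(allyloxy)-7-bromo-5-methoxy-3-methyl-2-(3,4,5-trimethoxyphenyl)-2,3-dihydrobenzofuran (formed in the flask) | C=CCOc1c(Br)c2O[C@@H](c3cc(OC)c(OC)c(OC)c3)[C@@H](C)c2cc1OC | intermediate
21 | (2R,3S,3aS)-3a-allyl-7-bromo-5-methoxy-3-methyl-2-(3,4,5-trimethoxyphenyl)-3,3a-dihydrobenzofuran-6(2H)-one | C=CC[C@]12C=C(OC)C(=O)C(Br)=C1O[C@@H](c1cc(OC)c(OC)c(OC)c1)[C@H]2C | intermediate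
22 | (2R,3S,3aS)-3a-allyl-5-methoxy-3-methyl-2-(3,4,5-trimethoxyphenyl)-3,3a-dihydrobenzofuran-6(2H)-one | C=CC[C@]12C=C(OC)C(=O)C=C1O[C@@H](c1cc(OC)c(OC)c(OC)c1)[C@H]2C | target

## Step count and least certain steps

Total step count: 9. Longest linear sequence: 8 steps (1 → 4 → 6 → 8 → 13 → 17 → 18 → 21 → 22); step 4 is a one-step branch.

**Step 5 (key step).** The likely failures are competing 1,2-addition, proton transfer from the methyl ketone of 10 to the lactone enolate, and anionic oligomerisation of the enone. The Claisen closure may also lag so that the open adduct persists, and too much acid in the cyclodehydration would epimerise C2. The fallback separates the two bond formations. It sets out from 8, which is converted (LiN(iPr)2, tBuMe2SiCl) into the silyl ketene acetal tert-butyl(dimethyl){[(4S,5R)-4-methyl-5-(3,4,5-trimethoxyphenyl)-4,5-dihydrofuran-2-yl]oxy}silane F1. F1 undergoes a Mukaiyama–Michael addition to 10 with catalytic Me3SiNTf2 at −78 °C, which gives 11 as an isolated compound after hydrolysis. KOtBu in THF then effects the Claisen closure to 12, and the same mild acid treatment brings the route back at 13.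

**Step 8.** O-Allylation should be fast. The danger is that the system rests at 20, either because attack by the hindered para carbon is slow or because the ether–dienone equilibrium is unfavourable. Slow insertion of zerovalent palladium into a C–Br bond would also remove catalyst. The fallback is kinetically controlled and uses no palladium. It sets out from 18, which is oxidised with PhI(OAc)2 in (CF3)2CHOH/CH2Cl2 at −20 °C in the presence of excess allyltrimethylsilane. The phenoxonium ion is trapped at C3a, anti to the methyl group (Hosomi–Sakurai-type dearomatisation of a 4-alkylphenol), and the route is rejoined at 21. It makes no new compound (F0). It must be kept cold, brief and buffered, because the ionising medium could epimerise C2.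

**Step 9.** Electron transfer may go into the dienone instead of the C–Br bond, with loss of the allyl group and rearomatisation, or with over-reduction; any acidity would epimerise C2. The fallback changes from electron transfer to a two-electron palladium hydride cycle. It sets out from 21, which is treated with Pd(OAc)2/PPh3 and HCO2H/Et3N in DMF at 50 °C (oxidative addition into the vinylic C–Br bond, formate-to-hydride exchange, reductive elimination). It comes back at 22 and makes no new compound (F0).

**Step 6.** Enolisation towards C3a instead of C5 would place selenium at C3a. Elimination towards C3 could then scramble that centre. The electron-rich phenol may also be over-oxidised by selenium-derived oxidants. The fallback carries the leaving group through the annulation and sets out from 8: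
- Sulfenylation (LiN(iPr)2, PhSSPh) gives (3S,4R,5R)-4-methyl-3-(phenylsulfanyl)-5-(3,4,5-trimethoxyphenyl)dihydrofuran-2(3H)-one F2.
- The softer enolate of F2 is taken through the step 5 protocol with 10 to give (2R,3R,3aR)-5-methoxy-3-methyl-3a-(phenylsulfanyl)-2-(3,4,5-trimethoxyphenyl)-3,3a,4,5-tetrahydrobenzofuran-6(2H)-one F3.
- One equivalent of 3-chloroperbenzoic acid at −78 °C gives the sulfoxide (2R,3R,3aR)-5-methoxy-3-methyl-3a-(phenylsulfinyl)-2-(3,4,5-trimethoxyphenyl)-3,3a,4,5-tetrahydrobenzofuran-6(2H)-one F4.
- Warming F4 in PhMe over CaCO3 causes syn-elimination into C3a–C4. The C3 hydrogen is anti to sulfur and cannot take part. Tautomerisation returns the route at 17.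

## Further compounds

F1 | step 5 | tert-butyl(dimethyl){[(4S,5R)-4-methyl-5-(3,4,5-trimethoxyphenyl)-4,5-dihydrofuran-2-yl]oxy}silane | CC(C)(C)[Si](C)(C)OC1=C[C@H](C)[C@H](c2cc(OC)c(OC)c(OC)c2)O1
F2 | step 6 | (3S,4R,5R)-4-methyl-3-(phenylsulfanyl)-5-(3,4,5-trimethoxyphenyl)dihydrofuran-2(3H)-one | O=C1O[C@@H](c2cc(OC)c(OC)c(OC)c2)[C@@H](C)[C@@H]1Sc1ccccc1
F3 | step 6 | (2R,3R,3aR)-5-methoxy-3-methyl-3a-(phenylsulfanyl)-2-(3,4,5-trimethoxyphenyl)-3,3a,4,5-tetrahydrobenzofuran-6(2H)-one, C5 epimers | COC1C[C@]2(Sc3ccccc3)C(=CC1=O)O[C@@H](c1cc(OC)c(OC)c(OC)c1)[C@H]2C
F4 | step 6 | (2R,3R,3aR)-5-methoxy-3-methyl-3a-(phenylsulfinyl)-2-(3,4,5-trimethoxyphenyl)-3,3a,4,5-tetrahydrobenzofuran-6(2H)-one, C5 and sulfur epimers | COC1C[C@]2(S(=O)c3ccccc3)C(=CC1=O)O[C@@H](c1cc(OC)c(OC)c(OC)c1)[C@H]2C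
F0 | step 8 | none | none
F0 | step 9 | none | none
A1 | alternative 1 | (2R,3S)-6-(allyloxy)-7-bromo-5-methoxy-3-methyl-2-(3,4,5-trimethoxyphenyl)-2,3-dihydrobenzofuran | C=CCOc1c(Br)c2O[C@@H](c3cc(OC)c(OC)c(OC)c3)[C@@H](C)c2cc1OC
A2 | alternative 1 | 2-(allyloxy)-3-bromo-5-(1-diazoethyl)-1-methoxy-4-[(3,4,5-trimethoxybenzyl)oxy]benzene | C=CCOc1c(Br)c(OCc2cc(OC)c(OC)c(OC)c2)c(C(C)=[N+]=[N-])cc1OC
A3 | alternative 2 | (6S)-6-allyl-3-isopropoxy-4-methoxy-6-[(1R,2S)-1-(tert-butyldimethylsilyloxy)-1-(3,4,5-trimethoxyphenyl)propan-2-yl]cyclohexa-2,4-dien-1-one | C=CC[C@@]1(C=C(OC)C(OC(C)C)=CC1=O)[C@H](C)[C@@H](O[Si](C)(C)C(C)(C)C)c1cc(OC)c(OC)c(OC)c1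
A4 | alternative 2 | 4-[(3S,4R)-2-allyl-4-(tert-butyldimethylsilyloxy)-3-methyl-4-(3,4,5-trimethoxyphenyl)but-1-en-1-yl]-3-isopropoxy-4-methoxycyclobut-2-en-1-one (alkene geometry and ring C4 not specified) | C=CCC(=CC1(OC)C(OC(C)C)=CC1=O)[C@H](C)[C@@H](O[Si](C)(C)C(C)(C)C)c1cc(OC)c(OC)c(OC)c1
A5 | alternative 3 | (2R,3S,3aR,5S)-3a-allyl-5-methoxy-3-methyl-5-(phenylsulfonyl)-2-(3,4,5-trimethoxyphenyl)-3,3a,4,5-tetrahydrobenzofuran-6(2H)-one | C=CC[C@]12C[C@](OC)(S(=O)(=O)c3ccccc3)C(=O)C=C1O[C@@H](c1cc(OC)c(OC)c(OC)c1)[C@H]2C
A6 | alternative 3 | methyl 2-[(3R,4S,5R)-3-allyl-3-[2-methoxy-2-(phenylsulfonyl)ethyl]-4-methyl-5-(3,4,5-trimethoxyphenyl)oxolan-2-ylidene]acetate (alkene geometry and sulfone carbon not specified) | C=CC[C@]1(CC(OC)S(=O)(=O)c2ccccc2)C(=CC(=O)OC)O[C@@H](c2cc(OC)c(OC)c(OC)c2)[C@H]1C
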